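The runs were computed from invented constants; scatter was added.

I counted Q against L. Here L and Q are end groups of two kinds, J links, Z rings and E the other product, and the suspects are the steps listed below.

| flask | L | Q | remark | time |
|---|---|---|---|---|
| Tuesday's | 0.50 M | 0.26 M | run made earlier |  |
| Friday's | 0.50 M | 0.39 M | run made earlier |  |
| Monday's | 0.75 M | 0.525 M | run made earlier |  |
| flask | 0.50 M | 0.525 M |  | 8.0 min |

- Tuesday's (time / min: L / %, Z / %, J / %): 0.833: 18, 48, 5; 2.50: 9, 51, 0; 4.00: 4, 50, 1; 6.00: 5, 54, 0; 10.0: 3, 54, 0
- Friday's (time / min: L / %, Z / %, J / %): 2.00: 7, 77, 1; 4.00: 7, 77, 0; 6.00: 3, 82, 1; 8.00: 2, 78, 0; 10.0: 3, 76, 1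
- Monday's (time / min: L / %, Z / %, J / %): 0.833: 11, 65, 6; 1.33: 8, 66, 2; 2.50: 5, 68, 1; 5.00: 3, 72, 0; 10.0: 4, 72, 1

(each reading ± 1.5 percentage points)

- a species is counted by the L in it: one E counts as two
- on the list of suspects stand: L + Q -> Z; 2 L -> E; L + Q <-> J
- the reaction counts as stopped when no species that holds the L changes by six tenths of a point or more over the second half of the time

- which holds at 8.0 min: what has brought the reaction to rest, or that it has not come to rest (forward and back rates have come level / it is still moving / all of L has reacted / Q has run out first)
- conversion of L at 8.0 min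
- amount of Z at 8.0 min, in percent of the L charged

The first setting I could turn was Q, and by hand each Z costs one Q, so I kept one quantity, which for the asked flask came to 105%: the allowance, Q charged over L charged, which is the Z that the Q can pay for in percent of the L charged. On the runs, allowances of 52.0%, 78.0% and 70.0% stood against last readings of Z of 54% on Tuesday, 76% on Friday and 72% on Monday, as near as readings good to 1.5 percentage points can tell. The second setting was L: Monday's Q with L lowered from 0.75 M to 0.50 M lifts the allowance above 100%, so I took L as the limiting reagent and expected Z to fall short of 100% by what E took. The third was time, and by hand it helps while L stands, but Monday's Z read 72% at 5.00 min and 72% at 10.0 min, so on the strength of that run, which had a different charge, I expected the flask to be flat by 8.0 min.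

The forecast gave all of L has reacted, a conversion of 99.8% and Z at 91%, on the ground that “In the flask Q is in slight excess, so L is limiting”.

The flask gave all of L has reacted, a conversion of >99.9% and Z at 94.1%.

    L + Q → Z, rate k1*[L] as long as [Q] is above zero (k = 0.238 s⁻¹)
    2 L → E (k = 0.0592 L mol⁻¹ s⁻¹)
    L + Q ⇌ J (K = 27.5 L mol⁻¹, k = 0.758 L mol⁻¹ s⁻¹)

In the flask, by 0.800 min L stood at 1.58%, J at 15.2%, Z at 77.4% and E at 5.88%, with 99.4% of the turnover to E up to the asked time behind it. By 4.00 min in the flask, with Q at 10.4% of its own charge, J had fallen to 0.183% and Z had risen to 93.9%, which is 11 points under the allowance. The same flask with 0.21 M of Q has an allowance of 42.0%, and it ended with Q at 0% of its own charge and, in percent of the L charged, E at 54.7%, L at 3.31% and Z at 42.0%.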